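## Analysis of the target

CNP0265879.1 (C30H32O4) is the C2-symmetric head-to-head [2+2] dimer of the lindenane lactone chloranthalactone A. Lindenane numbering is used throughout: C1–C15, primes for the second half, α/β with the angular methyl C14 as β. The same numbers are kept for the eudesmane and germacrane precursors.

A cyclobutane C8–C9–C9'–C8' carries two identical tetracyclic halves, nine rings in all. Each half consists of:
- a cyclopropane (C1–C2–C3);
- a five-membered ring A (C1, C3, C4, C5, C10) with the exocyclic methylene C4=C15;
- a six-membered ring B (C5–C10);
- an α-methylbutenolide (C7=C11, C12, O, C8).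

There are twelve stereocentres (C1, C3, C5, C8, C9, C10 and their primed partners). Rings A and B are trans-fused (H5 α, C14 β). The cyclopropane methylene C2 lies on the β face, cis to C14. Both cyclobutane bonds of each half leave ring B on its α face, anti to C14, with the two lactone oxygens trans on the four-membered ring.

The sensitive groups are the acid-labile vinylcyclopropane (C15=C4–C3), the butenolides with their acidic C6–H, and the strained cyclobutane. The cyclobutane holds two adjacent fully substituted, oxygen-bearing carbons and can revert under short-wave light.

The cyclobutane is not the real problem. The problem is each half: the trans 5/6 fusion fixes the torsion about C5–C10, so a β-oriented C2 is almost eclipsed with C14. Any closure of ring A or delivery of a CH2 under steric control therefore tends to give the epimer with C2 anti to C14.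

The feature used here is that ring A plus C2 (C1–C5, C10) is a six-carbon ring with one extra bond, C1–C3, i.e. a 1,3-cycloeudesmane. In a chair trans-decalin C2 and C10 are both "up" carbons. Closing C1–C3 on the α side therefore leaves C2 cis to C14 by geometry and not by steric choice. In addition, the fifteen carbons, the C8 oxygen and the C7=C11 alkene of each half are those of the achiral ten-membered ketone germacrone.

## Retrosynthetic reasoning

**Target 14 to chloranthalactone A 13.** The bonds C8–C8' and C9–C9' are cut. No other construction of two adjacent fully substituted carbons in a four-membered ring competes with a light-driven dimerisation. It is kept, but only as the closing operation. It has to select the α faces and the head-to-head, anti arrangement.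

**13 to lindena-4(15),7(11)-dien-8-one 7.** The lactone C12–O bond and the oxidation level of C12 are removed, by way of 11, 10 and 8. The isopropylidene ketone of 7 already holds C11, C12 and C13. Only the methyl group syn to the carbonyl has to be raised to the acid level. An s-cis 2-siloxydiene (8) and singlet oxygen do this with the required Z geometry.

**7 to the eudesmane 5 (key disconnection).** The bond C1–C3 is cut, so the 3/5 ring pair becomes one six-membered ring A. The cut is made here because it turns the contra-steric cis C2/C14 relation into the ordinary geometry of a trans-decalin. C4=C15 can also be carried through as an allyl unit: C3 is made nucleophilic as the γ-carbon of an allylmetal (C15–metal, C3=C4), and C1 is made electrophilic as an equatorial 1β-sulfonate. The forward step has to be a 3-exo-tet displacement with inversion at C1.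

**5 to alcohol 3.** Only the two handles are removed: the mesylate at O1 (4) and the allylic chloride at C15. No skeletal bond is touched.

**3 to epoxide 2.** The bond C5–C10 is cut, which opens both six-membered rings to the ten-membered ring. The forward transannular cyclisation starts at the epoxide. It keeps the C1–O stereocentre and sets C5 and C10 through a chair-like crossing of the ring. It ends in the C4=C15 alkene that the target needs.

**2 to germacrone 1.** The epoxide oxygen is removed. All chirality of the route enters here, by a catalytic asymmetric epoxidation of an achiral, commercial C15 ketone.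

## Alternatives that were turned down

**Alternative 1:** (textbook) C8–C8'/C9–C9' as the bonds of the key step, i.e. [2+2] photodimerisation of 13. The monomer is made by intramolecular carbene cyclopropanation (C3–C1 and C3–C2 in one step) of the trans-2-vinylcyclohexyl diazoketone A1, followed by methylenation of the C4 ketone and butenolide annulation. The cycloaddition itself is not disputed and also closes the chosen route (step 10). What is turned down is a plan that rests on it, because it halves the molecule but leaves every hard stereocentre in the monomer. In A1 the C1 configuration depends on which face of a freely rotating vinyl group meets the carbene, and nothing in the substrate encodes the congested β-cyclopropane. The route passes through a trans-hydrindanone with an epimerisable C5–H. It needs diazo chemistry, starts from a racemic cyclohexenone ester and is long and linear.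

**Alternative 2:** C1–C3 and C5–C10 together, by a transannular (3+2) reaction of the allyl cation C3–C4–C5 with the C1=C10 alkene. The cation would be generated from an activated 3-hydroxygermacrone A2, and loss of H15 would follow. On paper this folds the macrocycle into the 3/5/6 tricycle in one step. The E geometry of both alkenes encodes all four stereocentres. It was turned down because the nucleophilic terminus C1 can close on C5 instead of C3. That closure gives a five-membered ring and a tertiary C10 cation, and should be far easier than closure to a three-membered ring, so the hydroazulene skeleton is expected. In addition, the ring methylene C3 of 1 has no selective oxidation, since ene-type oxidants prefer the methyl groups. A2 would therefore need its own macrocycle synthesis.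

**Alternative 3:** C3–C4, by Pd(0)-catalysed intramolecular C(sp3)–H alkenylation of a purchased cyclopropyl group in the enol triflate A3. This closes ring A with C4=C15 in place. It was turned down on stereochemical grounds. In the trans-diequatorial palladacycle the torsion about C5–C10 fixes the rotamer about C10–C1. The cyclopropane CH2 that can reach palladium while the other CH2 straddles C5 is the one that places C2 anti to C14. The natural isomer needs C2 nearly eclipsed with C14 in the transition state. The substrate bias thus opposes the target, and a chiral ligand would have to override it. The trans precursor also costs as many steps as the carbene route.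

Key step: step 5

Assumption: germacrone 1 and the D-fructose-derived Shi ketone are taken as commercial; 1 is treated as achiral because its planar-chiral ring conformers interconvert rapidly at the reaction temperature.

## Route

Step 1
Reactants: 1 germacrone, (1(10)E,4E)-germacra-1(10),4,7(11)-trien-8-one
Product: 2 (1R,10R)-1,10-epoxygermacra-4E,7(11)-dien-8-one
Conditions: D-fructose-derived Shi ketone (30 mol %), Oxone (1.0 equiv), K2CO3, Bu4NHSO4, MeCN–dimethoxymethane–aq. borate buffer (pH 10.5), 0 °C
Reagents that add atoms: Oxone (potassium peroxymonosulfate), [K+].[O-]S(=O)(=O)OO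
Why: Shi asymmetric epoxidation of an E-trisubstituted alkene; only the outer face of a ring alkene of 1 is open and the planar-chiral conformers interconvert, so the chiral dioxirane selects conformer and face together (dynamic kinetic resolution), and the spiro transition-state model for this ketone predicts the (1R,10R)-epoxide. One equivalent of oxidant, the electron-poor C7=C11 enone alkene and the position of the isopropylidene group next to the outer face of C4=C5 should direct the oxidant to C1=C10.

Step 2
Reactants: 2 (1R,10R)-1,10-epoxygermacra-4E,7(11)-dien-8-one
Product: 3 1β-hydroxy-5αH-eudesma-4(15),7(11)-dien-8-one (10β-methyl, trans-decalin)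
Conditions: Cp2TiCl2 (2.2 equiv), Mn dust, THF, 20 °C; 1 M HCl work-up
Reagents that add atoms: none
Why: Titanocene(III) epoxide opening (Nugent–RajanBabu type) gives the tertiary C10 radical, which adds across the ring to C5 of the C4=C5 alkene; the tertiary C4 radical is trapped by a second Ti(III) and loses a β-hydrogen from the methyl group, which gives the exocyclic C4=C15 alkene. C1 keeps its C–O configuration, and the chair-like crossed conformer of the E,E-ring sets C5 and C10 as the trans-decalin with axial 10β-methyl, 5α-H and equatorial 1β-OH.

Step 3
Reactants: 3 1β-hydroxy-5αH-eudesma-4(15),7(11)-dien-8-one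
Product: 4 1β-mesyloxy-5αH-eudesma-4(15),7(11)-dien-8-one
Conditions: MsCl, Et3N, DMAP (cat.), CH2Cl2, 0 °C
Reagents that add atoms: methanesulfonyl chloride, CS(=O)(=O)Cl
Why: Standard sulfonylation of an equatorial secondary alcohol with retention at C1; the neopentyl position next to quaternary C10 makes the mesylate inert to intermolecular substitution and elimination in the next step.

Step 4
Reactants: 4 1β-mesyloxy-5αH-eudesma-4(15),7(11)-dien-8-one
Product: 5 15-chloro-1β-mesyloxy-5αH-eudesma-3,7(11)-dien-8-one
Conditions: NCS (1.1 equiv), PhSeCl (5 mol %), CH2Cl2, 20 °C
Reagents that add atoms: N-chlorosuccinimide, O=C1CCC(=O)N1Cl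
Why: Selenium-catalysed ene-type allylic chlorination of a 1,1-disubstituted alkene with shift of the double bond: chlorine ends on the terminal carbon C15 and the axial hydrogen of the methylene C3 is lost in preference to the hindered methine H5. The enone alkene is too electron-poor to react, and the regioisomeric 3-chloro-4(15)-ene would feed the same allylmetal in step 5.

Step 5
Reactants: 5 15-chloro-1β-mesyloxy-5αH-eudesma-3,7(11)-dien-8-one
Product: 7 lindena-4(15),7(11)-dien-8-one (H1, H3, H5 α; C2 and C14 β), via allylzinc chloride 6 (not isolated)
Conditions: Zn dust (activated), NaI (20 mol %), DMA, 0.01 M, 25 to 50 °C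
Reagents that add atoms: none
Why: Proposed new method: zinc inserts into the allylic C15–Cl bond (iodide-assisted) to give the σ-allylzinc 6, whose γ-carbon C3 displaces the mesylate at C1 in an intramolecular SE2' process, so that C1–C3 forms while C4=C15 is regenerated. The closest known reactions are the zinc-mediated 1,3-elimination of 1,3-dihalides and 1,3-dimesylates (Gustavson-type cyclopropane synthesis), the nickel-catalysed cross-electrophile coupling of allylic ethers with 1,3-placed alkyl halides to vinylcyclopropanes, and the base-induced closure of 4-sulfonyloxycyclohexanones to bicyclo[3.1.0]hexan-2-ones. The closure is 3-exo-tet and turns the six-membered ring A into the cyclopropane C1–C2–C3 plus the five-membered ring C1, C3, C4, C5, C10. C1 is set by inversion: the equatorial 1β-mesylate is anti-periplanar to C2–C3, its rear lobe points to the α face of the ring, and H1 stays α. C3 is set because only the α lobe of the C3=C4 π bond can reach that rear lobe, and C2, an "up" carbon of the half-chair like C10, is thereby left on the β face, cis to C14, whatever the steric cost. Site selectivity is secured by structure: attack through C15 would give a bridgehead alkene, C5 is not part of the allyl system, and the hindered, cross-ring C8 enone cannot be reached intramolecularly, while high dilution suppresses intermolecular addition. No cation is formed at C1, so the Wagner–Meerwein shift of the anti-periplanar C5–C10 bond that rules the solvolysis of such sulfonates has no entry. The step converts a plain decalin into the complete carbon skeleton of one half of the target with C1, C3, C5 and C10 correct.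

Step 6
Reactants: 7 lindena-4(15),7(11)-dien-8-one
Product: 8 8-(tert-butyldimethylsilyloxy)lindena-4(15),7,11(12)-triene (2-siloxydiene C8=C7–C11=C12)
Conditions: TBSOTf (1.3 equiv), Et3N (2 equiv), CH2Cl2, 0 °C
Reagents that add atoms: tert-butyldimethylsilyl triflate, CC(C)(C)[Si](C)(C)OS(=O)(=O)C(F)(F)F
Why: Soft enolisation of an α-isopropylidene ketone: loss of a proton from the methyl group syn to the carbonyl (C12) relieves the allylic strain between that methyl and the oxygen and gives the conjugated 2-siloxydiene, whereas enolisation towards the neopentyl C9 keeps this strain. The amine buffer protects the vinylcyclopropane from acid.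

Step 7
Reactants: 8 8-(tert-butyldimethylsilyloxy)lindena-4(15),7,11(12)-triene
Product: 10 (Z)-8-oxolindena-4(15),7(11)-dien-12-al, via siloxy endoperoxide 9 (not isolated)
Conditions: O2, tetraphenylporphyrin (cat.), visible light, CH2Cl2, −78 °C; then Et3N (0.5 equiv), −78 to 0 °C
Reagents that add atoms: dioxygen, O=O
Why: Singlet-oxygen [4+2] cycloaddition to the electron-rich s-cis siloxydiene (much faster than an ene reaction at the 1,1-disubstituted C4=C15), then Kornblum–DeLaMare fragmentation: only C12 carries a hydrogen next to the O–O bond, so C12 becomes the aldehyde and the silyl peroxyketal at C8 collapses to the ketone. The bridge between C8 and C12 fixes the Z geometry that the lactone needs.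

Step 8
Reactants: 10 (Z)-8-oxolindena-4(15),7(11)-dien-12-al
Product: 11 8β-hydroxylindena-4(15),7(11)-dien-12,8-olide (ring-closed form of the Z-keto acid)
Conditions: NaClO2, NaH2PO4, 2-methyl-2-butene (excess), t-BuOH–H2O, 0 to 20 °C
Reagents that add atoms: sodium chlorite, [Na+].[O-]Cl=O
Why: Pinnick oxidation of the enal at about pH 4, mild enough for the vinylcyclopropane, with the alkene scavenger taking up hypochlorous acid before it can reach C4=C15. The Z-γ-keto acid closes spontaneously to the hydroxybutenolide; the configuration at C8 is lost again in step 9.

Step 9
Reactants: 11 8β-hydroxylindena-4(15),7(11)-dien-12,8-olide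
Product: 13 chloranthalactone A, lindena-4(15),7(11),8-trien-12,8-olide, via 8-acetate 12 (not isolated)
Conditions: Ac2O, pyridine, DMAP (cat.), 60 °C
Reagents that add atoms: none
Why: Acetylation of the tertiary lactol hydroxyl and base-induced elimination; C9 is the only neighbour of C8 that carries hydrogen, so the γ-alkylidene butenolide C8=C9 is the only possible alkene, and no acid touches the vinylcyclopropane.

Step 10
Reactants: 13 chloranthalactone A (two molecules)
Product: 14 CNP0265879.1, the C2-symmetric head-to-head anti [2+2] dimer (bonds C8–C8' and C9–C9')
Conditions: hν (365 nm, Pyrex), degassed benzene (0.3 M), 20 °C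
Reagents that add atoms: none
Why: [2+2] photodimerisation of a γ-alkylidene butenolide through its triplet state: the first bond C9–C9' leaves two tertiary, oxygen-substituted and allyl-type radicals at C8 and C8', which explains the head-to-head sense, and their coupling closes the ring. Both bonds form on the α face of ring B because the axial C14 methyl next to C9 shields the β face, and the anti (C2) arrangement keeps the two lactones and the two tricycles apart; this sets C8, C9, C8' and C9'.

## Compound list

1 | germacrone, (1(10)E,4E)-germacra-1(10),4,7(11)-trien-8-one | C/C1=C\CC/C(C)=C/CC(=C(C)C)C(=O)C1 | starting material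
2 | (1R,10R)-1,10-epoxygermacra-4E,7(11)-dien-8-one | C[C@@]12CC(=O)C(=C(C)C)C/C=C(\C)CC[C@H]1O2 | intermediate
3 | 1β-hydroxy-5αH-eudesma-4(15),7(11)-dien-8-one | C=C1CC[C@@H](O)[C@@]2(C)[C@H]1CC(=C(C)C)C(=O)C2 | intermediate
4 | 1β-mesyloxy-5αH-eudesma-4(15),7(11)-dien-8-one | C=C1CC[C@@H](OS(C)(=O)=O)[C@@]2(C)[C@H]1CC(=C(C)C)C(=O)C2 | intermediate
5 | 15-chloro-1β-mesyloxy-5αH-eudesma-3,7(11)-dien-8-one | ClCC1=CC[C@@H](OS(C)(=O)=O)[C@@]2(C)[C@H]1CC(=C(C)C)C(=O)C2 | intermediate
6 | allylzinc chloride from 5 (zinc on C15, C3=C4; not isolated) | Cl[Zn]CC1=CC[C@@H](OS(C)(=O)=O)[C@@]2(C)[C@H]1CC(=C(C)C)C(=O)C2 | intermediate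
7 | lindena-4(15),7(11)-dien-8-one | C=C1[C@H]2C[C@H]2[C@@]2(C)[C@H]1CC(=C(C)C)C(=O)C2 | intermediate
8 | 8-(tert-butyldimethylsilyloxy)lindena-4(15),7,11(12)-triene | C=C1[C@H]2C[C@H]2[C@@]2(C)[C@H]1CC(C(C)=C)=C(O[Si](C)(C)C(C)(C)C)C2 | intermediate
9 | 8α,12-epidioxy-8β-(tert-butyldimethylsilyloxy)lindena-4(15),7(11)-diene (not isolated) | C=C1[C@H]2C[C@H]2[C@@]2(C)[C@H]1CC1=C(C)COO[C@@]1(O[Si](C)(C)C(C)(C)C)C2 | intermediate
10 | (Z)-8-oxolindena-4(15),7(11)-dien-12-al | C=C1[C@H]2C[C@H]2[C@@]2(C)[C@H]1C/C(=C(\C)C=O)C(=O)C2 | intermediate
11 | 8β-hydroxylindena-4(15),7(11)-dien-12,8-olide | C=C1[C@H]2C[C@H]2[C@@]2(C)[C@H]1CC1=C(C)C(=O)O[C@@]1(O)C2 | intermediate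
12 | 8β-acetoxylindena-4(15),7(11)-dien-12,8-olide (not isolated) | C=C1[C@H]2C[C@H]2[C@@]2(C)[C@H]1CC1=C(C)C(=O)O[C@@]1(OC(C)=O)C2 | intermediate
13 | chloranthalactone A, lindena-4(15),7(11),8-trien-12,8-olide | C=C1[C@H]2C[C@H]2[C@@]2(C)[C@H]1CC1=C(C)C(=O)OC1=C2 | intermediate
14 | CNP0265879.1, head-to-head anti [2+2] dimer of 13 | C=C1[C@H]2C[C@H]2[C@@]2(C)[C@H]1CC1=C(C)C(=O)O[C@]13[C@H]2[C@H]1[C@@]2(C)[C@@H]4C[C@@H]4C(=C)[C@@H]2CC2=C(C)C(=O)O[C@@]213 | target

## Step count and least certain steps

Total step count: 10. Longest linear sequence: 10 (fully linear from 1).

**Step 5 (key step, proposed new method).**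
- Most likely failure: the displacement at the neopentyl carbon C1 is slower than loss of the allylzinc by protonation or by intermolecular addition to a ketone.
- A second failure: zinc(II) salts promote ionisation of the mesylate, with migration of the anti-periplanar C5–C10 bond.
- Fallback with known chemistry, from 4:
  - Ozonolysis of the electron-rich C4=C15 alkene (O3, CH2Cl2–MeOH, −78 °C, then Me2S; the enone alkene is left) would give 1β-mesyloxy-15-noreudesm-7(11)-ene-4,8-dione F1.
  - Kinetic deprotonation at C3 (KHMDS, THF, −78 to 0 °C) would close the same C1–C3 bond by the classical enolate 3-exo-tet displacement of a γ-sulfonyloxy ketone. This gives 15-norlindena-7(11)-ene-4,8-dione F2.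
  - Wittig methylenation (Ph3P=CH2) of the unconjugated C4 ketone comes back to the route at 7.

**Step 1.**
- The oxidant may divide between C1=C10 and C4=C5.
- Facial control may be incomplete if both ring conformers fit the catalyst.
- Fallback, from 1:
  - The ring is folded directly by an enantioselective iodonium-induced transannular cyclisation (NIS with a chiral phosphoramidite promoter). Reversible attack at C4=C5 is unproductive there.
  - This would give 1β-iodo-5αH-eudesma-4(15),7(11)-dien-8-one F3.
  - Allylic chlorination as in step 4 would give 15-chloro-1β-iodo-5αH-eudesma-3,7(11)-dien-8-one F4.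
  - The zinc closure of F4, with a better leaving group, comes back to the route at 7.

**Step 4.**
- Hydrogen may be lost from C5 instead of C3.
- Chlorine may be transferred to the isopropylidene group.
- Fallback, from 4:
  - Allylic hydroxylation (SeO2 cat., t-BuOOH), which is selective for the ring methylene, would give 3α-hydroxy-1β-mesyloxy-5αH-eudesma-4(15),7(11)-dien-8-one F5.
  - SOCl2 would convert F5 with allylic transposition and come back to the route at 5.

**Step 6.**
- Enolisation may go towards C9 or to the methyl group anti to the carbonyl. The diene would then not form or could not reach the s-cis shape.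
- Fallback, from 7:
  - The isopropylidene group is given up. Retro-aldol cleavage (aq. NaOH, EtOH, reflux) would give 11,12,13-trinorlindena-4(15)-en-8-one F6.
  - Its kinetic C7 enolate (LDA) and methyl pyruvate would give the aldol adduct methyl 11-hydroxy-8-oxolindena-4(15)-en-12-oate F7.
  - Brief acid-promoted dehydration and enol lactonisation comes back to the route at 13.

**Step 10.**
- Head-to-tail or syn pairing may occur.
- Energy may be wasted through the vinylcyclopropane.
- The dimer may revert on prolonged irradiation.
- Fallback, from 13:
  - The two bonds are made one after the other by electron transfer. Cathodic hydrodimerisation at the δ-carbon C9 (DMF, Et4NOTs, divided cell) would give the 9,9'-linked bis(8,9-dihydrobutenolide) F8.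
  - Double deprotonation at C8/C8' (LDA) and oxidative coupling of the bis-dienolate (I2 or anodic) would close C8–C8' and come back to the route at 14.

## Further compounds

F1 | step 5 | 1β-mesyloxy-15-noreudesm-7(11)-ene-4,8-dione | O=C1CC[C@@H](OS(C)(=O)=O)[C@@]2(C)[C@H]1CC(=C(C)C)C(=O)C2
F2 | step 5 | 15-norlindena-7(11)-ene-4,8-dione | O=C1[C@H]2C[C@H]2[C@@]2(C)[C@H]1CC(=C(C)C)C(=O)C2
F3 | step 1 | 1β-iodo-5αH-eudesma-4(15),7(11)-dien-8-one | C=C1CC[C@@H](I)[C@@]2(C)[C@H]1CC(=C(C)C)C(=O)C2
F4 | step 1 | 15-chloro-1β-iodo-5αH-eudesma-3,7(11)-dien-8-one | ClCC1=CC[C@@H](I)[C@@]2(C)[C@H]1CC(=C(C)C)C(=O)C2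
F5 | step 4 | 3α-hydroxy-1β-mesyloxy-5αH-eudesma-4(15),7(11)-dien-8-one | C=C1[C@H](O)C[C@@H](OS(C)(=O)=O)[C@@]2(C)[C@H]1CC(=C(C)C)C(=O)C2
F6 | step 6 | 11,12,13-trinorlindena-4(15)-en-8-one | C=C1[C@H]2C[C@H]2[C@@]2(C)[C@H]1CCC(=O)C2
F7 | step 6 | methyl 11-hydroxy-8-oxolindena-4(15)-en-12-oate (mixture at C7 and C11) | C=C1[C@H]2C[C@H]2[C@@]2(C)[C@H]1CC(C(=O)C2)C(C)(O)C(=O)OC
F8 | step 10 | 9,9'-linked bis(8,9-dihydrochloranthalactone A) | C=C1[C@H]2C[C@H]2[C@@]2(C)[C@H]1CC1=C(C)C(=O)O[C@@H]1[C@H]2[C@H]1[C@@]2(C)[C@@H]4C[C@@H]4C(=C)[C@@H]2CC2=C(C)C(=O)O[C@@H]21
A1 | alternative 1 | trans-2-diazoacetyl-1-methyl-1-vinylcyclohexan-5-one type diazoketone (C10 methyl and vinyl, C5 diazoacetyl, C8 ketone) | C=C[C@]1(C)CC(=O)CC[C@H]1C(=O)C=[N+]=[N-]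
A2 | alternative 2 | 3-hydroxygermacrone, 3-hydroxygermacra-1(10)E,4E,7(11)-trien-8-one | C/C1=C\C[C@H](O)/C(C)=C/CC(=C(C)C)C(=O)C1
A3 | alternative 3 | trans-3-cyclopropyl-3-methyl-4-[1-(triflyloxy)vinyl]cyclohexanone | C=C(OS(=O)(=O)C(F)(F)F)[C@@H]1CCC(=O)C[C@@]1(C)C1CC1
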